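The runs were generated by integration from invented constants; the scatter is artificial.

Don't read the flat tails of these runs as an equilibrium. In the delta run at 5.00 h, X, D and J add up to 101% of the charge, so G is gone within the scatter. That delta tail is a split frozen when G ran out: kinetic control, not thermodynamic control.

| flask | G | remark | time |
|---|---|---|---|
| theta | 5.3 × 10⁻⁴ M | run made earlier |  |
| eta | 0.0057 M | run made earlier |  |
| delta | 0.060 M | run made earlier |  |
| south | 6.0 × 10⁻⁴ M |  | 10 h |
| south-west | 0.0020 M |  | 10 h |
| north | 0.0060 M |  | 10 h |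
| south-east | 0.015 M |  | 10 h |
| east | 0.050 M |  | 10 h |

| run | time / h | X / % | D / % | J / % |
|---|---|---|---|---|
| theta | 0.417 | 56.4 | 0.5 | 0 |
| theta | 0.833 | 80.7 | 0.1 | 0.4 |
| theta | 1.33 | 92.8 | 0 | 0.1 |
| theta | 2.50 | 98.6 | 0.5 | 0.1 |
| theta | 5.00 | 99.8 | 0.6 | 0 |
| eta | 1.00 | 83.4 | 3.1 | 0.1 |
| eta | 2.00 | 94.2 | 3.1 | 0.6 |
| eta | 3.00 | 95.7 | 3.3 | 0.6 |
| eta | 4.00 | 96.1 | 3.1 | 0.6 |
| eta | 5.00 | 96.2 | 3.6 | 0.7 |
| delta | 0.417 | 45.6 | 23.1 | 1.9 |
| delta | 1.33 | 67.5 | 25.5 | 4.0 |
| delta | 2.50 | 70.7 | 25.5 | 3.6 |
| delta | 4.00 | 70.5 | 25.9 | 4.2 |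
| delta | 5.00 | 70.3 | 26.4 | 4.1 |

(scatter of a reading: 0.3 percentage points)

- in percentages every species weighs as the G in it: one D or J counts as two
- "hardly changes" means that all values lie within two and a half points (for a concentration: within two and a half percent of the largest)

1. share of X in all that became X or D or J for south, south-west, north, south-east, east, in this order
2. the course of these numbers from the first flask to the last (falls all the way / falls, then rises / rises, then falls / hardly changes / rises all the way)

From eta to delta the charge grows by a factor 10.5 and (D+J)/X by a factor 9.71. So I take the rival route as one order higher in G than ring closure.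

Let g be the fraction of the charge still G. Each bit of G lost then becomes X with chance one over (one plus a·g), where a is K times the starting G. K is the partition constant, the rival rate over the closure rate per unit of G. Integrating g from one to zero gives the X share: ln(one plus a), divided by a.

For small a, a is close to two times (D+J)/X. The eta run at 5.00 h therefore reads K = 15.7 M⁻¹, with the scatter of D and J in it. My K gives delta 70.5%, and the delta readings give 69.7%. The theta run stands at 99.8% X by 5.00 h, and the asked 10 h is longer than that, so I use the end share.

The forecast calls this “a kinetic partition, not an equilibrium” and takes K as 15.5 per M, against my 15.7 M⁻¹. It gives 99.5%, 98.5%, 95.7%, 89.9%, 74%: falls all the way.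

The flasks give 99.5%, 98.5%, 95.6%, 89.9%, 73.8%: falls all the way.

    G → X (k = 2.00 h⁻¹)
    2 G → D (k = 13.0 M⁻¹ h⁻¹)
    G + X → J (k = 2.50 M⁻¹ h⁻¹)

At east the forecast parts from the flask by 0.2 percentage points. In east, G stands at 0% at 10.0 h, and X reads 73.8% then and 73.8% at 100 h: the later hours add nothing to the share. Now put K to use. For east, a is 0.784, and ln(one plus a) over a gives 73.8%, against the flask's 73.8%.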